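**Retrosynthetic overview**

1. The target is epicatechin-(4β→6)-epiafzelechin-(4β→8)-epicatechin-(4β→6)-epicatechin; the last operation is global hydrogenolysis of the benzylated, C8-brominated tetramer 20.
2. Key disconnection: the pyran ring of the epiafzelechin unit (O1, C2, C3, C4, C4a, C8a) and its C4–C8 bond to the lower dimer are made together from the trans-2-aryl-2,3-dihydrobenzofuran-3-carbaldehyde 17, whose five-membered ring O1–C2–C4–C4a–C8a carries C3 as the exocyclic formyl carbon. C2 shifts from C4 to C3 (ring expansion 5→6) and the C4 cation set free is arylated by C8 of dimer 7.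
3. Enabling feature: C4 is benzylic to the phloroglucinol-type A ring (oxygen on C5, C7 and O1 on C8a) and vicinal to the oxygen-bearing C3, and the migrating C2 carries O1 and the 4-oxyphenyl ring; a 3-oxyflavan-4-yl cation is therefore the 1,2-shift partner of a 3-formyl-dihydrobenzofuran.
4. Aldehyde 17 comes from (2S)-flavanone 12 (chromone 10 + boronic acid 11) by oxidative ring contraction (6→5) to ester 13, C7 bromination, Friedel–Crafts attachment of epicatechin unit B (4β to C5 of the benzofuran, the later C6) and ester→aldehyde adjustment.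
5. Units B, C and D come from (−)-epicatechin with their rings intact (electrophiles 4 and 5, nucleophile 6, 4β→6 dimer 7). Ring order for the epiafzelechin unit: chromone pyranone → flavanone → contracted dihydrofuran → re-expanded pyran.

Key step: step 14

Assumption: in step 8 (R)-t-BuPyOx is written as the ligand antipode that delivers the (2S)-flavanone; if the sense of induction is the opposite, its enantiomer is used.

**Route**

Step 1
Reactants: 1 (−)-epicatechin
Product: 2 5,7,3',4'-tetra-O-benzyl-(−)-epicatechin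
Conditions: BnBr (4.4 equiv), K2CO3, DMF, 0 °C → rt
Reagents that add atoms: benzyl bromide, BrCc1ccccc1
Why: Williamson etherification of the four phenolic OH groups with carbonate as base should leave the secondary 3-OH and both stereocentres untouched.

Step 2
Reactants: 2 5,7,3',4'-tetra-O-benzyl-(−)-epicatechin
Product: 3 3,5,7,3',4'-penta-O-benzyl-(−)-epicatechin
Conditions: NaH, BnBr, DMF, 0 °C → rt
Reagents that add atoms: benzyl bromide, BrCc1ccccc1
Why: Williamson benzylation of the secondary alkoxide completes the protection without touching a stereocentre.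

Step 3
Reactants: 3 3,5,7,3',4'-penta-O-benzyl-(−)-epicatechin
Product: 4 3,5,7,3',4'-penta-O-benzyl-4β-(2-ethoxyethoxy)epicatechin
Conditions: DDQ (2 equiv), 2-ethoxyethanol, CH2Cl2, rt
Reagents that add atoms: 2-ethoxyethanol, CCOCCO
Why: DDQ benzylic oxidation removes hydride from C4 and the flavan-4-yl cation is trapped by the alcohol anti to the 3-benzyloxy group, which sets the 4β (3,4-trans) configuration.

Step 4
Reactants: 4 3,5,7,3',4'-penta-O-benzyl-4β-(2-ethoxyethoxy)epicatechin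
Product: 5 8-bromo-3,5,7,3',4'-penta-O-benzyl-4β-(2-ethoxyethoxy)epicatechin
Conditions: NBS (1.05 equiv), CH2Cl2, −78 → 0 °C
Reagents that add atoms: N-bromosuccinimide, O=C1CCC(=O)N1Br
Why: Electrophilic aromatic bromination should take place at C8, the less hindered of the two free A-ring positions, as established for 5,7-di-O-benzylflavans.

Step 5
Reactants: 3 3,5,7,3',4'-penta-O-benzyl-(−)-epicatechin
Product: 6 8-bromo-3,5,7,3',4'-penta-O-benzylepicatechin
Conditions: NBS (1.05 equiv), CH2Cl2, −78 → 0 °C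
Reagents that add atoms: N-bromosuccinimide, O=C1CCC(=O)N1Br
Why: The same C8-selective electrophilic aromatic bromination blocks C8, so that only C6 stays nucleophilic.

Step 6
Reactants: 4 3,5,7,3',4'-penta-O-benzyl-4β-(2-ethoxyethoxy)epicatechin; 6 8-bromo-3,5,7,3',4'-penta-O-benzylepicatechin
Product: 7 [3,5,7,3',4'-penta-O-benzylepicatechin]-(4β→6)-[8-bromo-3,5,7,3',4'-penta-O-benzylepicatechin]
Conditions: TMSOTf (0.2 equiv), 6 (3 equiv), 4 Å MS, CH2Cl2, −78 °C, slow addition of 4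
Reagents that add atoms: none
Why: TMSOTf ionises the C4–O bond of 4 and the flavan-4-yl cation undergoes Friedel–Crafts attack by the only free A-ring carbon (C6) of 6 anti to the 3-benzyloxy group, which gives the 4β→6 bond; excess 6 and slow addition suppress self-condensation.

Step 7
Reactants: 8 1-[2,4-bis(benzyloxy)-6-hydroxyphenyl]ethan-1-one
Product: 10 5,7-bis(benzyloxy)-4H-chromen-4-one, via enaminone 9 (not isolated)
Conditions: Me2NCH(OMe)2, toluene, 100 °C; concentrate; then conc. HCl, CH2Cl2, rt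
Reagents that add atoms: N,N-dimethylformamide dimethyl acetal, CN(C)C(OC)OC
Why: Condensation of the methyl ketone with DMF dimethyl acetal and acid-induced addition–elimination of the phenol on the enaminone is the standard chromone synthesis; no stereocentre is formed.

Step 8
Reactants: 10 5,7-bis(benzyloxy)-4H-chromen-4-one; 11 [4-(benzyloxy)phenyl]boronic acid
Product: 12 (2S)-5,7-bis(benzyloxy)-2-[4-(benzyloxy)phenyl]chroman-4-one
Conditions: Pd(OCOCF3)2 (5 mol%), (R)-t-BuPyOx (6 mol%), NH4PF6 (30 mol%), H2O (5 equiv), ClCH2CH2Cl, 60 °C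
Reagents that add atoms: none
Why: Pd(II)/PyOx-catalysed asymmetric conjugate addition of an arylboronic acid to a chromone, in which the ligand controls the face of carbopalladation and sets C2 as S.

Step 9
Reactants: 12 (2S)-5,7-bis(benzyloxy)-2-[4-(benzyloxy)phenyl]chroman-4-one
Product: 13 methyl (2S,3S)-4,6-bis(benzyloxy)-2-[4-(benzyloxy)phenyl]-2,3-dihydro-1-benzofuran-3-carboxylate (trans)
Conditions: PhI(OAc)2 (1.2 equiv), HC(OMe)3, H2SO4 (cat.), rt
Reagents that add atoms: trimethyl orthoformate, COC(OC)OC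
Why: Hypervalent-iodine oxidative ring contraction of a flavanone: the enol ether is iodinated at C3 and the A-ring carbon shifts from C4 to C3 as PhI leaves (1,2-aryl shift), the former carbonyl carbon becoming the ester carbon; C2 is not involved and the trans ester is the stable isomer.

Step 10
Reactants: 13 methyl (2S,3S)-4,6-bis(benzyloxy)-2-[4-(benzyloxy)phenyl]-2,3-dihydro-1-benzofuran-3-carboxylate
Product: 14 methyl (2S,3S)-4,6-bis(benzyloxy)-2-[4-(benzyloxy)phenyl]-7-bromo-2,3-dihydro-1-benzofuran-3-carboxylate (trans)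
Conditions: NBS (1.0 equiv), CH2Cl2, −78 → 0 °C
Reagents that add atoms: N-bromosuccinimide, O=C1CCC(=O)N1Br
Why: Electrophilic aromatic bromination should go to C7 (next to the ring oxygen and less hindered than C5 between the two benzyloxy groups), by analogy with the C8 bromination of flavans.

Step 11
Reactants: 14 methyl (2S,3S)-4,6-bis(benzyloxy)-2-[4-(benzyloxy)phenyl]-7-bromo-2,3-dihydro-1-benzofuran-3-carboxylate; 5 8-bromo-3,5,7,3',4'-penta-O-benzyl-4β-(2-ethoxyethoxy)epicatechin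
Product: 15 methyl trans-4,6-bis(benzyloxy)-2-[4-(benzyloxy)phenyl]-7-bromo-5-(8-bromo-3,5,7,3',4'-penta-O-benzylepicatechin-4β-yl)-2,3-dihydro-1-benzofuran-3-carboxylate
Conditions: TMSOTf (0.2 equiv), 14 (2 equiv), 4 Å MS, CH2Cl2, −78 °C
Reagents that add atoms: none
Why: TMSOTf-mediated Friedel–Crafts coupling of the flavan-4-yl cation from 5 with the only free ring position (C5) of 14, anti to the 3-benzyloxy group (4β); the ester is inert to the Lewis acid and the C8 bromine of 5 blocks self-condensation.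

Step 12
Reactants: 15 methyl trans-4,6-bis(benzyloxy)-2-[4-(benzyloxy)phenyl]-7-bromo-5-(8-bromo-3,5,7,3',4'-penta-O-benzylepicatechin-4β-yl)-2,3-dihydro-1-benzofuran-3-carboxylate
Product: 16 [trans-4,6-bis(benzyloxy)-2-[4-(benzyloxy)phenyl]-7-bromo-5-(8-bromo-3,5,7,3',4'-penta-O-benzylepicatechin-4β-yl)-2,3-dihydro-1-benzofuran-3-yl]methanol
Conditions: i-Bu2AlH (2.5 equiv), CH2Cl2, −78 → 0 °C; Rochelle salt work-up
Reagents that add atoms: none
Why: DIBAL-H reduction of the methyl ester to the primary alcohol should leave aryl bromides, benzyl ethers and all stereocentres untouched.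

Step 13
Reactants: 16 [trans-4,6-bis(benzyloxy)-2-[4-(benzyloxy)phenyl]-7-bromo-5-(8-bromo-3,5,7,3',4'-penta-O-benzylepicatechin-4β-yl)-2,3-dihydro-1-benzofuran-3-yl]methanol
Product: 17 trans-4,6-bis(benzyloxy)-2-[4-(benzyloxy)phenyl]-7-bromo-5-(8-bromo-3,5,7,3',4'-penta-O-benzylepicatechin-4β-yl)-2,3-dihydro-1-benzofuran-3-carbaldehyde
Conditions: Dess–Martin periodinane, NaHCO3, CH2Cl2, 0 °C → rt
Reagents that add atoms: none
Why: Buffered Dess–Martin oxidation of the primary alcohol gives the aldehyde without epimerisation, and the trans arrangement is also the thermodynamic one.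

Step 14
Reactants: 17 trans-4,6-bis(benzyloxy)-2-[4-(benzyloxy)phenyl]-7-bromo-5-(8-bromo-3,5,7,3',4'-penta-O-benzylepicatechin-4β-yl)-2,3-dihydro-1-benzofuran-3-carbaldehyde; 7 [3,5,7,3',4'-penta-O-benzylepicatechin]-(4β→6)-[8-bromo-3,5,7,3',4'-penta-O-benzylepicatechin]
Product: 20 [8-bromo-penta-O-benzylepicatechin]-(4β→6)-[8-bromo-5,7,4'-tri-O-benzylepiafzelechin]-(4β→8)-[penta-O-benzylepicatechin]-(4β→6)-[8-bromo-penta-O-benzylepicatechin], via 3-silyloxyflavan-4-ylium triflate 18 (not isolated), via 3-O-trimethylsilyl tetramer 19 (not isolated)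
Conditions: 7 (2 equiv), TMSOTf (1.2 equiv), 4 Å MS, CH2Cl2 (5 mM), −78 → −40 °C; aq NaHCO3; then K2CO3, MeOH–THF, rt
Reagents that add atoms: none
Why: Proposed new method: TMSOTf silylates the formyl oxygen of 17, and the carbon of the resulting silyloxocarbenium ion (the later C3) accepts C2 in a suprafacial 1,2-shift from the ring carbon that becomes C4, C2 being pushed by the antiperiplanar lone pair of O1 and by its 4-benzyloxyphenyl group, so that the dihydrofuran ring expands to the pyran ring and the charge appears at C4 as the 5,7,8a-trioxygenated flavan-4-yl cation 18, which C8 of 7 captures to give 19 (desilylated on work-up). The closest known reaction types are the acid-induced 1,2-shift to an activated formyl carbon that opens the aldehyde–ketone rearrangement of α-aryl aldehydes (a retro-pinacol step, the reverse of a semipinacol ring contraction) and, for the second stage, the TMSOTf-mediated Friedel–Crafts coupling of flavan-4-yl cations; the exchange of an aliphatic silyloxocarbenium ion for a much better stabilised benzylic cation and the irreversible C–C bond formation drive the sequence. The pyran ring is closed by bond migration (one-carbon ring expansion 5→6) and not by cyclisation, with retention at the migrating C2, which keeps O1, aryl and H. C3 is set by the reacting rotamer of the trans aldehyde: the bulky O–Si group turns outward, away from the arene and its peri benzyloxy group (formyl H over the ring), which puts the oxygen cis to the 2-aryl group; C4 is then set by attack of 7 anti to the pseudo-axial 3-silyloxy group (4β), as for epicatechin-derived cations. The step needs C2 to migrate faster than H or the aryl carbon and faster than 7 attacks the activated formyl group, attack of 7 through C8 of its upper unit, and no self-arylation; the donor-substituted C2, the hindered α-branched formyl group, high dilution with excess 7 and the bromine atoms on C8 of units A, B and D are meant to secure this.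

Step 15
Reactants: 20 [8-bromo-penta-O-benzylepicatechin]-(4β→6)-[8-bromo-5,7,4'-tri-O-benzylepiafzelechin]-(4β→8)-[penta-O-benzylepicatechin]-(4β→6)-[8-bromo-penta-O-benzylepicatechin]
Product: 21 epicatechin-(4β→6)-epiafzelechin-(4β→8)-epicatechin-(4β→6)-epicatechin (CNP0103636.1)
Conditions: H2 (1 atm), Pd(OH)2/C, Et3N, THF–MeOH–H2O, rt
Reagents that add atoms: none
Why: Pd-catalysed hydrogenolysis should remove all eighteen benzyl ethers and the three aryl bromides (Et3N takes up HBr) without touching a stereocentre.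

**Compound list**

1 | (−)-epicatechin | Oc1cc(O)c2c(c1)O[C@H](c1ccc(O)c(O)c1)[C@H](O)C2 | starting material
2 | 5,7,3',4'-tetra-O-benzyl-(−)-epicatechin | c1(OCc4ccccc4)cc(OCc4ccccc4)c2c(c1)O[C@H](c3ccc(OCc4ccccc4)c(OCc4ccccc4)c3)[C@H](O)C2 | intermediate
3 | 3,5,7,3',4'-penta-O-benzyl-(−)-epicatechin | c1(OCc4ccccc4)cc(OCc4ccccc4)c2c(c1)O[C@H](c3ccc(OCc4ccccc4)c(OCc4ccccc4)c3)[C@H](OCc4ccccc4)C2 | intermediate
4 | 3,5,7,3',4'-penta-O-benzyl-4β-(2-ethoxyethoxy)epicatechin | c1(OCc4ccccc4)cc(OCc4ccccc4)c2c(c1)O[C@H](c3ccc(OCc4ccccc4)c(OCc4ccccc4)c3)[C@H](OCc4ccccc4)[C@H]2OCCOCC | intermediate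
5 | 8-bromo-3,5,7,3',4'-penta-O-benzyl-4β-(2-ethoxyethoxy)epicatechin | c1(OCc4ccccc4)cc(OCc4ccccc4)c2c(c1Br)O[C@H](c3ccc(OCc4ccccc4)c(OCc4ccccc4)c3)[C@H](OCc4ccccc4)[C@H]2OCCOCC | intermediate
6 | 8-bromo-3,5,7,3',4'-penta-O-benzylepicatechin | c1(OCc4ccccc4)cc(OCc4ccccc4)c2c(c1Br)O[C@H](c3ccc(OCc4ccccc4)c(OCc4ccccc4)c3)[C@H](OCc4ccccc4)C2 | intermediate
7 | [3,5,7,3',4'-penta-O-benzylepicatechin]-(4β→6)-[8-bromo-3,5,7,3',4'-penta-O-benzylepicatechin] | c1(OCc4ccccc4)cc(OCc4ccccc4)c2c(c1)O[C@H](c3ccc(OCc4ccccc4)c(OCc4ccccc4)c3)[C@H](OCc4ccccc4)[C@H]2c5c(OCc4ccccc4)c(Br)c6c(c5OCc4ccccc4)C[C@@H](OCc4ccccc4)[C@@H](c7ccc(OCc4ccccc4)c(OCc4ccccc4)c7)O6 | intermediate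
8 | 1-[2,4-bis(benzyloxy)-6-hydroxyphenyl]ethan-1-one | CC(=O)c1c(O)cc(OCc2ccccc2)cc1OCc1ccccc1 | starting material
9 | (E)-1-[2,4-bis(benzyloxy)-6-hydroxyphenyl]-3-(dimethylamino)prop-2-en-1-one | CN(C)/C=C/C(=O)c1c(O)cc(OCc2ccccc2)cc1OCc1ccccc1 | intermediate (not isolated)
10 | 5,7-bis(benzyloxy)-4H-chromen-4-one | O=c1ccoc2cc(OCc3ccccc3)cc(OCc3ccccc3)c12 | intermediate
11 | [4-(benzyloxy)phenyl]boronic acid | OB(O)c1ccc(OCc2ccccc2)cc1 | starting material
12 | (2S)-5,7-bis(benzyloxy)-2-[4-(benzyloxy)phenyl]chroman-4-one | O=C1C[C@@H](c3ccc(OCc4ccccc4)cc3)Oc2cc(OCc4ccccc4)cc(OCc4ccccc4)c12 | intermediate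
13 | methyl (2S,3S)-4,6-bis(benzyloxy)-2-[4-(benzyloxy)phenyl]-2,3-dihydro-1-benzofuran-3-carboxylate (trans) | COC(=O)[C@@H]1[C@@H](c3ccc(OCc4ccccc4)cc3)Oc2cc(OCc4ccccc4)cc(OCc4ccccc4)c12 | intermediate
14 | methyl (2S,3S)-4,6-bis(benzyloxy)-2-[4-(benzyloxy)phenyl]-7-bromo-2,3-dihydro-1-benzofuran-3-carboxylate (trans) | COC(=O)[C@@H]1[C@@H](c3ccc(OCc4ccccc4)cc3)Oc2c(Br)c(OCc4ccccc4)cc(OCc4ccccc4)c12 | intermediate
15 | methyl trans-4,6-bis(benzyloxy)-2-[4-(benzyloxy)phenyl]-7-bromo-5-(8-bromo-3,5,7,3',4'-penta-O-benzylepicatechin-4β-yl)-2,3-dihydro-1-benzofuran-3-carboxylate | COC(=O)[C@@H]1[C@@H](c3ccc(OCc4ccccc4)cc3)Oc2c(Br)c(OCc4ccccc4)c([C@H]5c6c(OCc4ccccc4)cc(OCc4ccccc4)c(Br)c6O[C@H](c7ccc(OCc4ccccc4)c(OCc4ccccc4)c7)[C@@H]5OCc4ccccc4)c(OCc4ccccc4)c12 | intermediate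
16 | [trans-4,6-bis(benzyloxy)-2-[4-(benzyloxy)phenyl]-7-bromo-5-(8-bromo-3,5,7,3',4'-penta-O-benzylepicatechin-4β-yl)-2,3-dihydro-1-benzofuran-3-yl]methanol | OC[C@@H]1[C@@H](c3ccc(OCc4ccccc4)cc3)Oc2c(Br)c(OCc4ccccc4)c([C@H]5c6c(OCc4ccccc4)cc(OCc4ccccc4)c(Br)c6O[C@H](c7ccc(OCc4ccccc4)c(OCc4ccccc4)c7)[C@@H]5OCc4ccccc4)c(OCc4ccccc4)c12 | intermediate
17 | trans-4,6-bis(benzyloxy)-2-[4-(benzyloxy)phenyl]-7-bromo-5-(8-bromo-3,5,7,3',4'-penta-O-benzylepicatechin-4β-yl)-2,3-dihydro-1-benzofuran-3-carbaldehyde | O=C[C@@H]1[C@@H](c3ccc(OCc4ccccc4)cc3)Oc2c(Br)c(OCc4ccccc4)c([C@H]5c6c(OCc4ccccc4)cc(OCc4ccccc4)c(Br)c6O[C@H](c7ccc(OCc4ccccc4)c(OCc4ccccc4)c7)[C@@H]5OCc4ccccc4)c(OCc4ccccc4)c12 | intermediate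
18 | 2,3-cis-5,7-bis(benzyloxy)-2-[4-(benzyloxy)phenyl]-8-bromo-6-(8-bromo-3,5,7,3',4'-penta-O-benzylepicatechin-4β-yl)-3-(trimethylsilyloxy)flavan-4-ylium triflate | c1cc(OCc4ccccc4)ccc1[C@H]2Oc3c(Br)c(OCc4ccccc4)c([C@H]5c6c(OCc4ccccc4)cc(OCc4ccccc4)c(Br)c6O[C@H](c7ccc(OCc4ccccc4)c(OCc4ccccc4)c7)[C@@H]5OCc4ccccc4)c(OCc4ccccc4)c3[CH+][C@H]2O[Si](C)(C)C.[O-]S(=O)(=O)C(F)(F)F | intermediate (not isolated)
19 | 3-O-trimethylsilyl ether (epiafzelechin unit) of tetramer 20 | c1cc(OCc4ccccc4)ccc1[C@H]2Oc3c(Br)c(OCc4ccccc4)c([C@H]5c6c(OCc4ccccc4)cc(OCc4ccccc4)c(Br)c6O[C@H](c7ccc(OCc4ccccc4)c(OCc4ccccc4)c7)[C@@H]5OCc4ccccc4)c(OCc4ccccc4)c3[C@H](c5c(OCc4ccccc4)cc(OCc4ccccc4)c6c5O[C@H](c7ccc(OCc4ccccc4)c(OCc4ccccc4)c7)[C@H](OCc4ccccc4)[C@H]6c5c(OCc4ccccc4)c(Br)c6c(c5OCc4ccccc4)C[C@@H](OCc4ccccc4)[C@@H](c7ccc(OCc4ccccc4)c(OCc4ccccc4)c7)O6)[C@H]2O[Si](C)(C)C | intermediate (not isolated)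
20 | [8-bromo-penta-O-benzylepicatechin]-(4β→6)-[8-bromo-5,7,4'-tri-O-benzylepiafzelechin]-(4β→8)-[penta-O-benzylepicatechin]-(4β→6)-[8-bromo-penta-O-benzylepicatechin] | c1cc(OCc4ccccc4)ccc1[C@H]2Oc3c(Br)c(OCc4ccccc4)c([C@H]5c6c(OCc4ccccc4)cc(OCc4ccccc4)c(Br)c6O[C@H](c7ccc(OCc4ccccc4)c(OCc4ccccc4)c7)[C@@H]5OCc4ccccc4)c(OCc4ccccc4)c3[C@H](c5c(OCc4ccccc4)cc(OCc4ccccc4)c6c5O[C@H](c7ccc(OCc4ccccc4)c(OCc4ccccc4)c7)[C@H](OCc4ccccc4)[C@H]6c5c(OCc4ccccc4)c(Br)c6c(c5OCc4ccccc4)C[C@@H](OCc4ccccc4)[C@@H](c7ccc(OCc4ccccc4)c(OCc4ccccc4)c7)O6)[C@H]2O | intermediate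
21 | epicatechin-(4β→6)-epiafzelechin-(4β→8)-epicatechin-(4β→6)-epicatechin (CNP0103636.1) | Oc1ccc([C@H]2Oc3cc(O)c([C@H]4c5c(O)cc(O)cc5O[C@H](c5ccc(O)c(O)c5)[C@@H]4O)c(O)c3[C@H](c3c(O)cc(O)c4c3O[C@H](c3ccc(O)c(O)c3)[C@H](O)[C@H]4c3c(O)cc4c(c3O)C[C@@H](O)[C@@H](c3ccc(O)c(O)c3)O4)[C@H]2O)cc1 | target

**Step count**

Total steps: 15. Longest linear sequence: 9 steps (8 → 10 → 12 → 13 → 14 → 15 → 16 → 17 → 20 → 21; the branch from 1 through 5 is equally long).

**Steps most likely to fail**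

1. Step 14 (Proposed new method). Several processes may divert it. Dimer 7 may attack the silyl-activated formyl group directly before C2 has migrated. A 1,2-hydride shift from the benzylic ring carbon followed by proton loss may aromatise the ring to a benzofuran. After the ring expansion, hydride shift or proton loss may lead to the flavan-3-one level. A stepwise C2–C bond heterolysis (retro-Prins course) may erode the configuration at C2. The reacting rotamer may give poor facial control at C3. The fallback gives up the cascade and builds the epiafzelechin unit as an ordinary flavan-4-yl electrophile by known reactions; it sets out from 12 (and uses 5 and 7) and comes back at 20. Flavanone 12 is reduced with NaBH4 to the 2,4-cis-flavan-4-ol F1 and dehydrated (p-TsOH, toluene, in the dark) to the flav-3-ene F2. Hydroboration–oxidation (BH3·THF, then NaOH/H2O2) places boron on C3 anti to the 2-aryl group and gives 5,7,4'-tri-O-benzylafzelechin F3 (2,3-trans). Dess–Martin oxidation gives the flavan-3-one F4, and L-Selectride (the catechin → epicatechin inversion protocol) gives 5,7,4'-tri-O-benzylepiafzelechin F5 (2,3-cis). NBS gives the 8-bromide F6, and TMSOTf coupling of F6 with 5 at its only free position C6 gives the (4β→6) dimer F7. DDQ/2-ethoxyethanol oxidises the only benzylic CH2 group (C4 of the epiafzelechin unit) to the 4β-(2-ethoxyethoxy) dimer F8, and TMSOTf coupling of F8 with 7 gives 20.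

2. Step 9. The 4-benzyloxyphenyl group may migrate from C2 to C3 instead of the A-ring carbon (isoflavone formation), the flavanone may be dehydrogenated to the flavone, or iodine(III) may oxidise the electron-rich rings. The fallback replaces the oxidative aryl shift by a Wolff ring contraction; it sets out from 12 and comes back at 13. Detrifluoroacetylative diazo transfer (LiHMDS, CF3CO2CH2CF3, −78 °C; then 4-acetamidobenzenesulfonyl azide, Et3N) passes through the 3-(trifluoroacetyl)flavanone F9 and gives the 3-diazoflavanone F10. Photolysis in methanol makes the A-ring carbon migrate to the carbene carbon and the ketene is trapped as the methyl ester, formed partly as the cis ester F11. NaOMe in MeOH equilibrates the mixture to the trans ester 13.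

3. Step 8. Carbopalladation of the peri-substituted chromone may be slow, so that protodeboronation of 11 takes over, or the enantioselectivity may be low or eroded by ring opening to the chalcone. The fallback obtains the enantiomer by resolution instead of asymmetric catalysis; it sets out from 10 and 11 and comes back at 12. Conjugate addition with an achiral catalyst (Pd(OCOCF3)2, 2,2'-bipyridine, aqueous conditions) gives the racemic flavanone F12. Kinetic resolution by Noyori transfer hydrogenation (RuCl(TsDPEN)(p-cymene), HCO2H/Et3N; the catalyst antipode that reduces the 2R ketone faster) converts the unwanted enantiomer into the (2R,4R)-cis-flavan-4-ol F13 and leaves (2S)-12, which is separated by chromatography.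

Further compounds
F1 | step 14 | (2S)-2,4-cis-5,7-bis(benzyloxy)-2-[4-(benzyloxy)phenyl]chroman-4-ol | O[C@H]1C[C@@H](c3ccc(OCc4ccccc4)cc3)Oc2cc(OCc4ccccc4)cc(OCc4ccccc4)c12
F2 | step 14 | (2S)-5,7-bis(benzyloxy)-2-[4-(benzyloxy)phenyl]-2H-chromene | C1=C[C@@H](c3ccc(OCc4ccccc4)cc3)Oc2cc(OCc4ccccc4)cc(OCc4ccccc4)c12
F3 | step 14 | 5,7,4'-tri-O-benzylafzelechin (2R,3S) | c1(OCc4ccccc4)cc(OCc4ccccc4)c2c(c1)O[C@H](c3ccc(OCc4ccccc4)cc3)[C@@H](O)C2
F4 | step 14 | (2R)-5,7-bis(benzyloxy)-2-[4-(benzyloxy)phenyl]chroman-3-one | c1(OCc4ccccc4)cc(OCc4ccccc4)c2c(c1)O[C@H](c3ccc(OCc4ccccc4)cc3)C(=O)C2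
F5 | step 14 | 5,7,4'-tri-O-benzylepiafzelechin (2R,3R) | c1(OCc4ccccc4)cc(OCc4ccccc4)c2c(c1)O[C@H](c3ccc(OCc4ccccc4)cc3)[C@H](O)C2
F6 | step 14 | 8-bromo-5,7,4'-tri-O-benzylepiafzelechin | c1(OCc4ccccc4)cc(OCc4ccccc4)c2c(c1Br)O[C@H](c3ccc(OCc4ccccc4)cc3)[C@H](O)C2
F7 | step 14 | [8-bromo-3,5,7,3',4'-penta-O-benzylepicatechin]-(4β→6)-[8-bromo-5,7,4'-tri-O-benzylepiafzelechin] | c1(OCc4ccccc4)c([C@H]5c6c(OCc4ccccc4)cc(OCc4ccccc4)c(Br)c6O[C@H](c7ccc(OCc4ccccc4)c(OCc4ccccc4)c7)[C@@H]5OCc4ccccc4)c(OCc4ccccc4)c2c(c1Br)O[C@H](c3ccc(OCc4ccccc4)cc3)[C@H](O)C2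
F8 | step 14 | [8-bromo-3,5,7,3',4'-penta-O-benzylepicatechin]-(4β→6)-[8-bromo-5,7,4'-tri-O-benzyl-4β-(2-ethoxyethoxy)epiafzelechin] | c1(OCc4ccccc4)c([C@H]5c6c(OCc4ccccc4)cc(OCc4ccccc4)c(Br)c6O[C@H](c7ccc(OCc4ccccc4)c(OCc4ccccc4)c7)[C@@H]5OCc4ccccc4)c(OCc4ccccc4)c2c(c1Br)O[C@H](c3ccc(OCc4ccccc4)cc3)[C@H](O)[C@H]2OCCOCC
F9 | step 9 | (2S)-5,7-bis(benzyloxy)-2-[4-(benzyloxy)phenyl]-3-(trifluoroacetyl)chroman-4-one | O=C1C(C(=O)C(F)(F)F)[C@@H](c3ccc(OCc4ccccc4)cc3)Oc2cc(OCc4ccccc4)cc(OCc4ccccc4)c12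
F10 | step 9 | (2R)-5,7-bis(benzyloxy)-2-[4-(benzyloxy)phenyl]-3-diazochroman-4-one | O=C1C(=[N+]=[N-])[C@@H](c3ccc(OCc4ccccc4)cc3)Oc2cc(OCc4ccccc4)cc(OCc4ccccc4)c12
F11 | step 9 | methyl (2S,3R)-4,6-bis(benzyloxy)-2-[4-(benzyloxy)phenyl]-2,3-dihydro-1-benzofuran-3-carboxylate (cis) | COC(=O)[C@H]1[C@@H](c3ccc(OCc4ccccc4)cc3)Oc2cc(OCc4ccccc4)cc(OCc4ccccc4)c12
F12 | step 8 | rac-5,7-bis(benzyloxy)-2-[4-(benzyloxy)phenyl]chroman-4-one | O=C1CC(c3ccc(OCc4ccccc4)cc3)Oc2cc(OCc4ccccc4)cc(OCc4ccccc4)c12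
F13 | step 8 | (2R,4R)-cis-5,7-bis(benzyloxy)-2-[4-(benzyloxy)phenyl]chroman-4-ol | O[C@@H]1C[C@H](c3ccc(OCc4ccccc4)cc3)Oc2cc(OCc4ccccc4)cc(OCc4ccccc4)c12
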